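**Plan**

- Retrosynthetic cuts: C14=C15 (methylenation), C12–C13 (alkylation of a lactate-derived enolate), C9–C11 ([3,3] shift from O7), C3–Br, C3–C4 (radical closure of ring A), then C10–C1 and C10–CH3 (two enolate alkylations of carvone).
- Forward: ring B is (S)-carvone. C10 is made quaternary, ring A is closed by hydrogen-atom-transfer radical addition of the isopropenyl group to a nitrile, and the C3 ketone becomes the equatorial bromide.
- The ring-B enone is transposed (epoxide, Wharton) to the 7-ol, which relays a two-carbon chain to C9. The chain is extended to the C12 iodide and joined to a C13–C14 unit.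
- Stereochemistry: C5 comes from carvone; C10 from alkylation anti to isopropenyl; the epoxide from axial attack at C7; C3 from equatorial hydride delivery followed by SN2 inversion.
- C9 is set by the suprafacial Claisen shift, and C13 comes from (S)-lactic acid through an acetal-controlled alkylation.

Key step: step 3

Remark: the target is read as a trans-decalin whose C9 side chain lies on the face of H-5, anti to the C10 methyl, with equatorial bromine cis to that methyl. All bicyclic compounds are numbered as in labdane (ring carbons C1–C10; methyls on C4, C4, C8, C10).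

**Route**

Step 1
Reactants: 1 (S)-carvone; 2 iodomethane
Product: 4 (5S,6R)-2,6-dimethyl-5-(prop-1-en-2-yl)cyclohex-2-en-1-one, via lithium dienolate 3 (not isolated)
Conditions: LiN(i-Pr)2 (1.05 equiv), THF, −78 °C; MeI, −78 → 0 °C
Reagents that add atoms: iodomethane (compound 2), CI
Why: Kinetic deprotonation at the α′ carbon gives the cross-conjugated enolate, and its methylation (enolate alkylation) should occur mainly anti to the isopropenyl group; the new centre is planarised again in step 2, so any cis epimer can be carried along.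

Step 2
Reactants: 4 (5S,6R)-2,6-dimethyl-5-(prop-1-en-2-yl)cyclohex-2-en-1-one; 5 acrylonitrile
Product: 7 3-[(1R,6R)-1,3-dimethyl-2-oxo-6-(prop-1-en-2-yl)cyclohex-3-en-1-yl]propanenitrile, via lithium enolate 6 (not isolated)
Conditions: LiN(i-Pr)2 (1.1 equiv), THF, −78 → −20 °C; recool to −78 °C, acrylonitrile (1.2 equiv) added slowly; AcOH quench at −78 °C
Reagents that add atoms: acrylonitrile (compound 5), C=CC#N
Why: The tetrasubstituted α′ enolate should undergo Michael addition to acrylonitrile on the face anti to the neighbouring isopropenyl group, which places the cyanoethyl arm trans and the methyl cis to it and so fixes the future C10, while the cold quench is meant to protonate the α-cyano carbanion before it can add further.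

Step 3
Reactants: 7 3-[(1R,6R)-1,3-dimethyl-2-oxo-6-(prop-1-en-2-yl)cyclohex-3-en-1-yl]propanenitrile
Product: 9 (5R,10R)-4,4,8,10-tetramethyldecal-7-ene-3,9-dione, via ketimine 8 (not isolated)
Conditions: Fe(acac)3 (0.5 equiv), PhSiH3 (2.5 equiv), degassed EtOH, 60 °C, argon; then 1 M aq HCl, THF, rt
Reagents that add atoms: water, O
Why: Fe(acac)3 and PhSiH3 in ethanol should form a trivalent iron hydride that transfers a hydrogen atom to the CH2 terminus of the isopropenyl group; the tertiary C4 radical then adds to the nitrile carbon to form the C3–C4 bond, and the iminyl radical is reduced by divalent iron and protonated by ethanol to ketimine 8, which aqueous acid hydrolyses to the C3 ketone. The closest known reaction type is the iron-hydride hydrogen-atom-transfer reductive cyclisation of alkenyl nitriles to cyclic ketones. Ring A closes in the 6-exo-dig mode. No stereocentre is created, and the trans ring fusion follows from the trans arrangement of the two arms on C5 and C10 set in steps 1 and 2. The step needs hydrogen-atom transfer to the electron-rich 1,1-disubstituted alkene and not to the electron-poor enone, which the polarity of the metal hydride should secure. It also needs closure to outrun capture of a second hydrogen atom, which is helped by the reversibility of the first transfer, by the absence of any other radical trap, and by the fact that the enone β-carbon could only be reached through a four-membered ring.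

Step 4
Reactants: 9 (5R,10R)-4,4,8,10-tetramethyldecal-7-ene-3,9-dione
Product: 10 (5R,7S,8S,10R)-7,8-epoxy-4,4,8,10-tetramethyldecalin-3,9-dione
Conditions: 30% aq H2O2, NaOH (0.5 equiv), MeOH, 0 °C
Reagents that add atoms: hydrogen peroxide, OO
Why: In this Weitz–Scheffer epoxidation the hydroperoxide anion should add axially to C7, anti to the C5–C4 bond and to the C10 methyl, so the oxirane forms on the face of H-5 while the saturated, hindered C3 ketone is left alone.

Step 5
Reactants: 10 (5R,7S,8S,10R)-7,8-epoxy-4,4,8,10-tetramethyldecalin-3,9-dione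
Product: 11 (3S,5R,7S,8S,10R)-7,8-epoxy-3-hydroxy-4,4,8,10-tetramethyldecalin-9-one
Conditions: LiBH(s-Bu)3 (1.1 equiv), THF, −78 °C; AcOH quench
Reagents that add atoms: none
Why: The bulky trialkylborohydride should attack the C3 carbonyl from the equatorial direction to give the axial alcohol and should spare the C9 carbonyl, which is flanked by two fully substituted carbons.

Step 6
Reactants: 11 (3S,5R,7S,8S,10R)-7,8-epoxy-3-hydroxy-4,4,8,10-tetramethyldecalin-9-one
Product: 12 (3R,5S,7S,8S,10R)-3-bromo-7,8-epoxy-4,4,8,10-tetramethyldecalin-9-one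
Conditions: CBr4 (2 equiv), PPh3 (2.2 equiv), CH2Cl2, 0 °C → rt
Reagents that add atoms: tetrabromomethane, BrC(Br)(Br)Br
Why: In the Appel reaction bromide should displace the axial oxyphosphonium group from the rear, so inversion turns the axial alcohol into the equatorial bromide that is cis to the C10 methyl.

Step 7
Reactants: 12 (3R,5S,7S,8S,10R)-3-bromo-7,8-epoxy-4,4,8,10-tetramethyldecalin-9-one
Product: 14 (3R,5S,7S,10S)-3-bromo-4,4,8,10-tetramethyldecal-8-en-7-ol, via epoxy hydrazone 13 (not isolated)
Conditions: N2H4·H2O (5 equiv), AcOH (cat.), MeOH, 0 °C → rt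
Reagents that add atoms: none
Why: In the Wharton transposition the C9 hydrazone opens the oxirane to an alkenyl diazene that loses N2, which moves the alkene to C8–C9 and leaves the C7–O bond untouched, so the 7-hydroxyl stays pseudo-axial on the face of H-5.

Step 8
Reactants: 14 (3R,5S,7S,10S)-3-bromo-4,4,8,10-tetramethyldecal-8-en-7-ol; 15 triethyl orthoacetate
Product: 17 ethyl 2-[(3R,5S,9S,10S)-3-bromo-4,4,8,10-tetramethyldecal-7-en-9-yl]acetate, via ketene acetal 16 (not isolated)
Conditions: MeC(OEt)3 (10 equiv), EtCO2H (cat.), xylene, 140 °C, EtOH distilled off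
Reagents that add atoms: triethyl orthoacetate (compound 15), CC(OCC)(OCC)OCC
Why: In the Johnson–Claisen rearrangement the [3,3] shift of ketene acetal 16 should pass the two-carbon unit suprafacially from the pseudo-axial O7 to C9 on the face of H-5, anti to the C10 methyl, which sets C9 and returns the alkene to C7–C8.

Step 9
Reactants: 17 ethyl 2-[(3R,5S,9S,10S)-3-bromo-4,4,8,10-tetramethyldecal-7-en-9-yl]acetate
Product: 18 2-[(3R,5S,9S,10S)-3-bromo-4,4,8,10-tetramethyldecal-7-en-9-yl]ethanol
Conditions: i-Bu2AlH (2.5 equiv), CH2Cl2, −78 → 0 °C; aq potassium sodium tartrate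
Reagents that add atoms: none
Why: Hydride reduction of the ester with the aluminium hydride should give the primary alcohol without touching the hindered secondary bromide or the trisubstituted alkene.

Step 10
Reactants: 18 2-[(3R,5S,9S,10S)-3-bromo-4,4,8,10-tetramethyldecal-7-en-9-yl]ethanol
Product: 19 (3R,5S,9S,10S)-3-bromo-9-(2-iodoethyl)-4,4,8,10-tetramethyldecal-7-ene
Conditions: I2, PPh3, imidazole, CH2Cl2, 0 °C → rt
Reagents that add atoms: iodine, II
Why: Appel-type iodination of the unhindered primary alcohol is an SN2 process that should leave all stereocentres untouched.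

Step 11
Reactants: 20 (S)-lactic acid; 21 pivalaldehyde
Product: 22 (2S,5S)-2-tert-butyl-5-methyl-1,3-dioxolan-4-one
Conditions: p-TsOH·H2O (cat.), pentane, reflux, water separator; crystallisation from pentane at −78 °C
Reagents that add atoms: pivalaldehyde (compound 21), CC(C)(C)C=O
Why: Acid-catalysed acetalisation under equilibrating conditions should favour the cis acetal, in which the lactate centre sets the configuration of the new acetal carbon, and crystallisation is expected to give it free of the trans isomer.

Step 12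
Reactants: 19 (3R,5S,9S,10S)-3-bromo-9-(2-iodoethyl)-4,4,8,10-tetramethyldecal-7-ene; 22 (2S,5S)-2-tert-butyl-5-methyl-1,3-dioxolan-4-one
Product: 24 (2S,5R)-5-{2-[(3R,5S,9S,10S)-3-bromo-4,4,8,10-tetramethyldecal-7-en-9-yl]ethyl}-2-tert-butyl-5-methyl-1,3-dioxolan-4-one, via lithium enolate 23 (not isolated)
Conditions: 22 (2 equiv), LiN(i-Pr)2 (2 equiv), THF, −78 °C; then 19, DMPU, −78 → −30 °C
Reagents that add atoms: dioxolanone (compound 22), C[C@@H]1O[C@H](C(C)(C)C)OC1=O
Why: This is an enolate alkylation with self-regeneration of the stereocentre: enolisation erases the lactate centre, but the acetal carbon should steer the primary iodide to the face anti to the tert-butyl group and so create the quaternary carbinol carbon with the configuration needed at C13.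

Step 13
Reactants: 24 (2S,5R)-5-{2-[(3R,5S,9S,10S)-3-bromo-4,4,8,10-tetramethyldecal-7-en-9-yl]ethyl}-2-tert-butyl-5-methyl-1,3-dioxolan-4-one
Product: 25 (2R)-4-[(3R,5S,9S,10S)-3-bromo-4,4,8,10-tetramethyldecal-7-en-9-yl]-2-methylbutane-1,2-diol
Conditions: LiBH4 (3 equiv), THF/MeOH, 0 °C → rt
Reagents that add atoms: none
Why: Borohydride reduction of the lactone-type carbonyl should open the acetal, with the liberated pivalaldehyde reduced as well, and give the primary–tertiary diol without displacing the hindered secondary bromide.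

Step 14
Reactants: 25 (2R)-4-[(3R,5S,9S,10S)-3-bromo-4,4,8,10-tetramethyldecal-7-en-9-yl]-2-methylbutane-1,2-diol
Product: 26 (2R)-4-[(3R,5S,9S,10S)-3-bromo-4,4,8,10-tetramethyldecal-7-en-9-yl]-2-hydroxy-2-methylbutanal
Conditions: SO3·pyridine (3 equiv), DMSO, Et3N, CH2Cl2, 0 °C
Reagents that add atoms: none
Why: Parikh–Doering oxidation should convert only the primary alcohol, since the tertiary carbinol cannot be oxidised and carries no epimerisable hydrogen.

Step 15
Reactants: 26 (2R)-4-[(3R,5S,9S,10S)-3-bromo-4,4,8,10-tetramethyldecal-7-en-9-yl]-2-hydroxy-2-methylbutanal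
Product: 27 (3R,5S,9S,10S,13R)-3-bromolabda-7,14-dien-13-ol
Conditions: Ph3PCH3Br (3.0 equiv), KN(SiMe3)2 (2.9 equiv), THF, 0 °C; then 26, 0 °C → rt
Reagents that add atoms: methyltriphenylphosphonium bromide, [Br-].C[P+](c1ccccc1)(c1ccccc1)c1ccccc1
Why: Wittig methylenation of the α-hydroxy aldehyde, with one equivalent of ylide consumed by the free hydroxyl, should give the vinyl carbinol and thus the target with C13 unchanged.

**Compound list**

1 | (S)-carvone, (5S)-2-methyl-5-(prop-1-en-2-yl)cyclohex-2-en-1-one | O=C1C(C)=CC[C@H](C(C)=C)C1 | starting material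
2 | iodomethane | CI | starting material
3 | cross-conjugated lithium dienolate of 1 (O–Li on C1; C1=C6 and C2=C3) | [Li]OC1=C[C@@H](C(C)=C)CC=C1C | intermediate
4 | (5S,6R)-2,6-dimethyl-5-(prop-1-en-2-yl)cyclohex-2-en-1-one (trans-6-methylcarvone) | O=C1C(C)=CC[C@H](C(C)=C)[C@H]1C | intermediate
5 | acrylonitrile | C=CC#N | starting material
6 | lithium dienolate of 4 (O–Li on C1; C1=C6 tetrasubstituted) | [Li]OC1=C(C)[C@@H](C(C)=C)CC=C1C | intermediate
7 | 3-[(1R,6R)-1,3-dimethyl-2-oxo-6-(prop-1-en-2-yl)cyclohex-3-en-1-yl]propanenitrile (cyanoethyl trans to isopropenyl) | O=C1C(C)=CC[C@H](C(C)=C)[C@@]1(C)CCC#N | intermediate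
8 | (5R,10R)-3-imino-4,4,8,10-tetramethyldecal-7-en-9-one (N–H ketimine, trans-fused) | O=C1C(C)=CC[C@@H]2C(C)(C)C(=N)CC[C@]21C | intermediate
9 | (5R,10R)-4,4,8,10-tetramethyldecal-7-ene-3,9-dione (trans-fused) | O=C1C(C)=CC[C@@H]2C(C)(C)C(=O)CC[C@]21C | intermediate
10 | (5R,7S,8S,10R)-7,8-epoxy-4,4,8,10-tetramethyldecalin-3,9-dione (oxirane on the face of H-5) | O=C1[C@@]2(C)O[C@H]2C[C@@H]3C(C)(C)C(=O)CC[C@]31C | intermediate
11 | (3S,5R,7S,8S,10R)-7,8-epoxy-3-hydroxy-4,4,8,10-tetramethyldecalin-9-one (axial 3-OH) | O=C1[C@@]2(C)O[C@H]2C[C@@H]3C(C)(C)[C@@H](O)CC[C@]31C | intermediate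
12 | (3R,5S,7S,8S,10R)-3-bromo-7,8-epoxy-4,4,8,10-tetramethyldecalin-9-one (equatorial Br) | O=C1[C@@]2(C)O[C@H]2C[C@@H]3C(C)(C)[C@H](Br)CC[C@]31C | intermediate
13 | C9 hydrazone of 12 (all ring stereocentres as in 12) | NN=C1[C@@]2(C)O[C@H]2C[C@@H]3C(C)(C)[C@H](Br)CC[C@]31C | intermediate
14 | (3R,5S,7S,10S)-3-bromo-4,4,8,10-tetramethyldecal-8-en-7-ol (7-OH on the face of H-5) | C1=C(C)[C@@H](O)C[C@@H]2C(C)(C)[C@H](Br)CC[C@]21C | intermediate
15 | triethyl orthoacetate | CC(OCC)(OCC)OCC | starting material
16 | 7-O-(1-ethoxyvinyl) ether of 14 (mixed ketene acetal, stereocentres as in 14) | C1=C(C)[C@@H](OC(=C)OCC)C[C@@H]2C(C)(C)[C@H](Br)CC[C@]21C | intermediate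
17 | ethyl 2-[(3R,5S,9S,10S)-3-bromo-4,4,8,10-tetramethyldecal-7-en-9-yl]acetate | CCOC(=O)C[C@H]1C(C)=CC[C@@H]2C(C)(C)[C@H](Br)CC[C@]21C | intermediate
18 | 2-[(3R,5S,9S,10S)-3-bromo-4,4,8,10-tetramethyldecal-7-en-9-yl]ethanol | OCC[C@H]1C(C)=CC[C@@H]2C(C)(C)[C@H](Br)CC[C@]21C | intermediate
19 | (3R,5S,9S,10S)-3-bromo-9-(2-iodoethyl)-4,4,8,10-tetramethyldecal-7-ene | ICC[C@H]1C(C)=CC[C@@H]2C(C)(C)[C@H](Br)CC[C@]21C | intermediate
20 | (S)-lactic acid | C[C@H](O)C(=O)O | starting material
21 | pivalaldehyde | CC(C)(C)C=O | starting material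
22 | (2S,5S)-2-tert-butyl-5-methyl-1,3-dioxolan-4-one (cis) | C[C@@H]1O[C@H](C(C)(C)C)OC1=O | intermediate
23 | lithium enolate of 22 (acetal carbon 2S retained) | [Li]OC1=C(C)O[C@H](C(C)(C)C)O1 | intermediate
24 | (2S,5R)-5-{2-[(3R,5S,9S,10S)-3-bromo-4,4,8,10-tetramethyldecal-7-en-9-yl]ethyl}-2-tert-butyl-5-methyl-1,3-dioxolan-4-one | C[C@]1(CC[C@H]2C(C)=CC[C@@H]3C(C)(C)[C@H](Br)CC[C@]32C)O[C@H](C(C)(C)C)OC1=O | intermediate
25 | (2R)-4-[(3R,5S,9S,10S)-3-bromo-4,4,8,10-tetramethyldecal-7-en-9-yl]-2-methylbutane-1,2-diol | OC[C@](C)(O)CC[C@H]1C(C)=CC[C@@H]2C(C)(C)[C@H](Br)CC[C@]21C | intermediate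
26 | (2R)-4-[(3R,5S,9S,10S)-3-bromo-4,4,8,10-tetramethyldecal-7-en-9-yl]-2-hydroxy-2-methylbutanal | O=C[C@](C)(O)CC[C@H]1C(C)=CC[C@@H]2C(C)(C)[C@H](Br)CC[C@]21C | intermediate
27 | (3R,5S,9S,10S,13R)-3-bromolabda-7,14-dien-13-ol (CNP0210577.1) | C=C[C@](C)(O)CC[C@H]1C(C)=CC[C@@H]2C(C)(C)[C@H](Br)CC[C@]21C | target

**Step count and risks**

Total step count: 15. Longest linear sequence: 14 steps (steps 1–10 and 12–15, from (S)-carvone); step 11 is a one-step side branch.

The three steps most likely to fail:

Step 6. The axial oxyphosphonium ion sits on a neopentyl-type carbon, so it may ionise, lose a proton toward C2, or trigger a 1,2-methyl shift from C4 faster than bromide attacks from the rear. The fallback avoids substitution at C3 altogether; it sets out from 10 and comes back at 12. The C3 ketone of 10, the only enolisable carbonyl, is converted with KN(SiMe3)2 and PhNTf2 (THF, −78 °C) into the C2–C3 enol triflate F1. A nickel-catalysed triflate–bromide exchange (Ni(cod)2 cat., LiBr, THF/DMA, rt) should give the alkenyl bromide F2. Hydrogen-atom-transfer hydrogenation (Mn(dpm)3 cat., PhSiH3, t-BuOOH, i-PrOH, rt) then puts hydrogen on C2 and delivers the second hydrogen to the α-bromo C3 radical along the axial line, away from the axial C4 methyl, which leaves bromine equatorial and gives 12.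

Step 3. Six-membered closure onto a nitrile is slow, so the tertiary radical may take up a second hydrogen atom (net hydrogenation of the isopropenyl group), or the iron hydride may reduce the enone, before ring A closes. The fallback generates the same radical by halogen abstraction, where the hydrogen-donor concentration can be kept low at will; it sets out from 7 and comes back at 9. Markovnikov addition of HBr (HBr in AcOH, 0 °C) to the isopropenyl group gives the tertiary bromide F3. Bu3SnH added by syringe pump with AIBN (benzene, 80 °C) forms the C4 radical, which closes onto the nitrile; the iminyl radical takes hydrogen from the stannane to give ketimine 8, and acid hydrolysis as in step 3 gives 9.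

Step 2. The α-cyano carbanion formed in the Michael addition may add to further acrylonitrile (anionic oligomerisation) or back onto C3 of the enone (a second, intramolecular Michael addition leading to a bicyclo[2.2.2]octanone). The fallback builds the arm from an allyl group; it sets out from 4 and comes back at 7. Enolate 6 is alkylated with allyl bromide (THF, −78 → 0 °C), again anti to the isopropenyl group, to give the 6-allyl ketone F4. Aldehyde-selective Wacker oxidation of the monosubstituted alkene (PdCl2(PhCN)2, CuCl2, AgNO2, O2, t-BuOH/MeNO2, rt) should give aldehyde F5. Condensation at the aldehyde with NH2OH·HCl and pyridine (EtOH, rt) gives aldoxime F6, which is dehydrated ((CF3CO)2O, Et3N, CH2Cl2, 0 °C) to nitrile 7.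

**Further compounds**

F1 | step 6 | C2–C3 enol triflate of 10, (5R,7S,8S,10R)-7,8-epoxy-4,4,8,10-tetramethyl-9-oxodecal-2-en-3-yl trifluoromethanesulfonate | O=C1[C@@]2(C)O[C@H]2C[C@@H]3C(C)(C)C(OS(=O)(=O)C(F)(F)F)=CC[C@]31C
F2 | step 6 | 3-bromo-7,8-epoxy-4,4,8,10-tetramethyldecal-2-en-9-one (alkenyl bromide, other stereocentres as in 10) | O=C1[C@@]2(C)O[C@H]2C[C@@H]3C(C)(C)C(Br)=CC[C@]31C
F3 | step 3 | 3-[(1R,6S)-6-(2-bromopropan-2-yl)-1,3-dimethyl-2-oxocyclohex-3-en-1-yl]propanenitrile | O=C1C(C)=CC[C@H](C(C)(C)Br)[C@@]1(C)CCC#N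
F4 | step 2 | (5R,6R)-6-allyl-2,6-dimethyl-5-(prop-1-en-2-yl)cyclohex-2-en-1-one (allyl trans to isopropenyl) | O=C1C(C)=CC[C@H](C(C)=C)[C@@]1(C)CC=C
F5 | step 2 | 3-[(1R,6R)-1,3-dimethyl-2-oxo-6-(prop-1-en-2-yl)cyclohex-3-en-1-yl]propanal | O=C1C(C)=CC[C@H](C(C)=C)[C@@]1(C)CCC=O
F6 | step 2 | oxime of F5 at the aldehyde carbon | O=C1C(C)=CC[C@H](C(C)=C)[C@@]1(C)CCC=NO
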